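**Plan**
Retrosynthesis: the three phenols are masked as MOM ethers and C8–CHO is traced back to C8–Br. Ring C is then cut at O1–C2 and at C3–C4, which separates ring A from the C2–C3 unit that carries ring B.
Enabling feature: C4 is a benzylic CH2 on C4a, and C4a is ortho to the O1-bearing C8a. Ring A is therefore a masked ortho-quinone methide whose two reactive ends (C4 and O1) are the atoms bonded to C3 and C2.
Forward: a ring A 2-(tosylmethyl)phenol (4 steps) and a ring B arylacetic acid (4 steps) are made separately. Step 9 joins them, forms C3–C4 and the O1–C2 acyl bond, and closes ring C as a lactone.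
The lactone is reduced to phenol plus primary alcohol, ring C is closed again as the ether (Mitsunobu), Br at C8 is exchanged for Li and formylated, and acid frees the phenols.
Stereochemistry: C3 (R) is the only stereocentre. It is set in step 9 by a chiral isothiourea that shields one face of its bound enolate, and no later step touches C3.
C8 carries Br rather than CHO during the annulation, because a salicylaldehyde, an activated arylacetic acid and base would condense to a 3-arylcoumarin (Perkin type). Br also blocks C8 against C-alkylation by the methide.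

Key step: step 9

Chroman numbering (O1, C2, C3, C4, C4a, C5 to C8, C8a; ring B primed) is used for the atoms of the target.
Assumption 1: the facial sense of (2S,3R)-HyperBTM [(2S,3R)-3-isopropyl-2-phenyl-3,4-dihydro-2H-benzo[4,5]thiazolo[3,2-a]pyrimidine] follows the usual model (attack anti to the C2 phenyl group of the S···O-locked (Z)-enolate), which corresponds to 3R here; if the lactone proved to be 3S, the equally available (2R,3S)-catalyst would be used with no other change.
Assumption 2: 1 is bought as a catalogue compound; it is otherwise one Vilsmeier–Haack formylation away from 5-methoxyresorcinol.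

Step 1
Reactants: 1 2,4-dihydroxy-6-methoxybenzaldehyde
Product: 2 2-hydroxy-6-methoxy-4-(methoxymethoxy)benzaldehyde
Conditions: MOMCl (1.05 equiv), i-Pr2NEt (1.2 equiv), CH2Cl2, 0 °C
Reagents that add atoms: chloromethyl methyl ether, COCCl
Why: O-alkylation of a phenol (MOM ether formation) that should stop at the 4-OH, because the 2-OH is held in a hydrogen bond to the formyl oxygen and is much less nucleophilic.

Step 2
Reactants: 2 2-hydroxy-6-methoxy-4-(methoxymethoxy)benzaldehyde
Product: 3 3-bromo-2-hydroxy-6-methoxy-4-(methoxymethoxy)benzaldehyde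
Conditions: NBS (1.0 equiv), i-Pr2NH (10 mol %), CH2Cl2, 0 °C
Reagents that add atoms: N-bromosuccinimide, O=C1CCC(=O)N1Br
Why: Electrophilic aromatic bromination directed by the free phenol: amine-modified NBS delivers bromine to the open ortho carbon C3 (between OH and OMOM), the site at which 2-hydroxy-4,6-dialkoxyaryl aldehydes and ketones are known to be halogenated, whereas C5 is crowded by two ether groups.

Step 3
Reactants: 3 3-bromo-2-hydroxy-6-methoxy-4-(methoxymethoxy)benzaldehyde
Product: 4 2-bromo-6-(hydroxymethyl)-5-methoxy-3-(methoxymethoxy)phenol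
Conditions: NaBH4 (1.0 equiv), THF–EtOH, 0 °C; pH 7 buffer; crude product used directly
Reagents that add atoms: none
Why: Borohydride reduction of an aldehyde, run cold and worked up at neutral pH because the trioxygenated ortho-hydroxybenzyl alcohol ionises easily, with aryl bromide and MOM ether inert to the reagent.

Step 4
Reactants: 4 2-bromo-6-(hydroxymethyl)-5-methoxy-3-(methoxymethoxy)phenol
Product: 5 2-bromo-5-methoxy-3-(methoxymethoxy)-6-[(4-methylphenyl)sulfonylmethyl]phenol
Conditions: TolSO2Na (1.5 equiv), AcOH (2 equiv), EtOH–H2O, rt to 40 °C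
Reagents that add atoms: sodium p-toluenesulfinate, Cc1ccc(cc1)S(=O)[O-].[Na+]
Why: SN1-type substitution of an electron-rich ortho-hydroxybenzyl alcohol by a sulfinate, the usual entry to 2-(sulfonylmethyl)phenols: the C5 and C7 oxygens let acetic acid ionise the benzylic C–O bond, the soft sulfur atom of the sulfinate captures the cation, and the acid is too weak to cleave the MOM ether.

Step 5
Reactants: 6 4-bromoresorcinol
Product: 7 1-bromo-2,4-bis(methoxymethoxy)benzene
Conditions: MOMCl (2.5 equiv), i-Pr2NEt (3 equiv), CH2Cl2, 0 °C to rt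
Reagents that add atoms: chloromethyl methyl ether, COCCl
Why: Double O-alkylation of a resorcinol to the bis-MOM ether, which protects both phenols against the organolithium steps and supplies the directing groups needed in step 7.

Step 6
Reactants: 7 1-bromo-2,4-bis(methoxymethoxy)benzene
Product: 9 2-[2,4-bis(methoxymethoxy)phenyl]ethan-1-ol, via aryllithium 8 (not isolated)
Conditions: n-BuLi (1.05 equiv), THF, −78 °C; ethylene oxide (2 equiv, THF solution), −78 °C to rt; H2O
Reagents that add atoms: ethylene oxide, C1CO1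
Why: Bromine–lithium exchange followed by SN2 opening of ethylene oxide by the aryllithium, a standard two-carbon homologation to a 2-arylethanol, with the epoxide added at −78 °C so that lithium does not migrate to the more acidic C3 position before the C–C bond forms.

Step 7
Reactants: 9 2-[2,4-bis(methoxymethoxy)phenyl]ethan-1-ol; 10 prenyl bromide (1-bromo-3-methylbut-2-ene)
Product: 12 2-[2,4-bis(methoxymethoxy)-3-(3-methylbut-2-en-1-yl)phenyl]ethan-1-ol, via dilithio species 11 (not isolated)
Conditions: n-BuLi (2.3 equiv), THF, 0 °C, 1.5 h; CuI (10 mol %), 10 (1.1 equiv), −78 °C to rt; H2O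
Reagents that add atoms: none
Why: Directed ortho-metalation and allylation: once the alcohol is deprotonated, the second equivalent of n-BuLi removes the ring proton that lies between the two MOM ethers (the most acidic one by their cooperative effect), and the copper-assisted aryllithium displaces bromide at the primary carbon of 10, the prenyl group being introduced only now so that no lithiation has to be run next to its benzylic-allylic CH2.

Step 8
Reactants: 12 2-[2,4-bis(methoxymethoxy)-3-(3-methylbut-2-en-1-yl)phenyl]ethan-1-ol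
Product: 14 2-[2,4-bis(methoxymethoxy)-3-(3-methylbut-2-en-1-yl)phenyl]acetic acid, via arylacetaldehyde 13 (not isolated)
Conditions: TEMPO (20 mol %), PhI(OAc)2 (2.5 equiv), MeCN–H2O 1:1, rt
Reagents that add atoms: water, O
Why: Oxoammonium-mediated oxidation (catalytic TEMPO with PhI(OAc)2 in aqueous acetonitrile) takes the primary alcohol through aldehyde 13 and its hydrate to the acid under nearly neutral conditions that leave the trisubstituted alkene, the MOM ethers and the electron-rich ring alone.

Step 9
Reactants: 5 2-bromo-5-methoxy-3-(methoxymethoxy)-6-[(4-methylphenyl)sulfonylmethyl]phenol; 14 2-[2,4-bis(methoxymethoxy)-3-(3-methylbut-2-en-1-yl)phenyl]acetic acid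
Product: 18 (3R)-8-bromo-3-[2,4-bis(methoxymethoxy)-3-(3-methylbut-2-en-1-yl)phenyl]-5-methoxy-7-(methoxymethoxy)-3,4-dihydro-2H-chromen-2-one, via pivalic mixed anhydride 15 (not isolated), via HyperBTM-bound ammonium enolate 16 (not isolated), via ring A ortho-quinone methide 17 (not isolated)
Conditions: 14 (1.4 equiv), t-BuCOCl (1.4 equiv), i-Pr2NEt (1.5 equiv), CH2Cl2, 0 °C, 20 min; then (2S,3R)-HyperBTM (10 mol %), 5, Cs2CO3 (2.5 equiv), −10 °C; cold pH 7 buffer, short silica plug, used at once
Reagents that add atoms: none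
Why: Cs2CO3 deprotonates the C8a phenol of 5 and the phenoxide, pushed by the C5 and C7 oxygens, expels p-toluenesulfinate to give methide 17, while the isothiourea is acylated by anhydride 15 and deprotonated to the (Z)-ammonium enolate 16, kept planar by a 1,5 S···O contact. The enolate carbon (C3) adds in Michael fashion to the exocyclic CH2 (C4) of 17, ring A regains aromaticity, and the C8a phenoxide displaces the catalyst from the acyl carbon C2, so ring C closes by a 6-exo-trig acyl substitution (lactonisation). This is the known isothiourea-catalysed formal (4+2) annulation of arylacetic acids with ortho-quinone methides released in situ from 2-(sulfonylmethyl)phenols, applied here to the less usual unsubstituted methide terminus. C3 is the only new stereocentre and is controlled by the catalyst: its pseudoaxial C2 phenyl group covers one enolate face, and attack on the open face of the (2S,3R)-bound enolate corresponds to 3R. The step needs capture of 17 to be faster than its self-condensation and than O-acylation side paths: 17 offers only C4 and O1 as reactive ends, bromine blocks C8, the remaining C6–H is flanked by two alkoxy groups, the heterogeneous carbonate keeps the methide concentration low, and the absence of a formyl group next to the phenol closes the Perkin-type path to a 3-arylcoumarin. The C3–H of the aryl lactone is acidic, which is why the reaction is run cold, quenched at neutral pH and followed at once by step 10.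

Step 10
Reactants: 18 (3R)-8-bromo-3-[2,4-bis(methoxymethoxy)-3-(3-methylbut-2-en-1-yl)phenyl]-5-methoxy-7-(methoxymethoxy)-3,4-dihydro-2H-chromen-2-one
Product: 19 2-bromo-6-{(2R)-2-[2,4-bis(methoxymethoxy)-3-(3-methylbut-2-en-1-yl)phenyl]-3-hydroxypropyl}-5-methoxy-3-(methoxymethoxy)phenol
Conditions: LiAlH4 (1.5 equiv), THF, −40 to 0 °C, 30 min; aq potassium sodium tartrate
Reagents that add atoms: none
Why: Hydride reduction of an aryl lactone to a phenol and a primary alcohol: addition of hydride to the activated aryl ester at low temperature is much faster than enolisation, so the C3 configuration should be carried over, and an aryl bromide is not attacked by LiAlH4 at or below 0 °C.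

Step 11
Reactants: 19 2-bromo-6-{(2R)-2-[2,4-bis(methoxymethoxy)-3-(3-methylbut-2-en-1-yl)phenyl]-3-hydroxypropyl}-5-methoxy-3-(methoxymethoxy)phenol
Product: 20 (3R)-8-bromo-3-[2,4-bis(methoxymethoxy)-3-(3-methylbut-2-en-1-yl)phenyl]-5-methoxy-7-(methoxymethoxy)-3,4-dihydro-2H-chromene
Conditions: PPh3 (1.5 equiv), DIAD (1.5 equiv), THF (0.02 M), 0 °C to rt
Reagents that add atoms: none
Why: Intramolecular Mitsunobu etherification (6-exo-tet), the usual ring C closure of isoflavan syntheses: the acidic ortho-bromophenol displaces the activated primary hydroxyl group at C2, a carbon that is not stereogenic, so C3 stays R.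

Step 12
Reactants: 20 (3R)-8-bromo-3-[2,4-bis(methoxymethoxy)-3-(3-methylbut-2-en-1-yl)phenyl]-5-methoxy-7-(methoxymethoxy)-3,4-dihydro-2H-chromene
Product: 22 (3R)-3-[2,4-bis(methoxymethoxy)-3-(3-methylbut-2-en-1-yl)phenyl]-5-methoxy-7-(methoxymethoxy)-3,4-dihydro-2H-chromene-8-carbaldehyde, via C8 aryllithium 21 (not isolated)
Conditions: n-BuLi (1.1 equiv), THF, −78 °C, 10 min; DMF (3 equiv), −78 to 0 °C; H2O
Reagents that add atoms: N,N-dimethylformamide, CN(C)C=O
Why: Bromine–lithium exchange and formylation with DMF (Bouveault aldehyde synthesis): exchange at −78 °C outruns any ortho-lithiation of ring B, the aryllithium is held by the flanking O1 and MOM oxygens, and there is no acidic proton near C3.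

Step 13
Reactants: 22 (3R)-3-[2,4-bis(methoxymethoxy)-3-(3-methylbut-2-en-1-yl)phenyl]-5-methoxy-7-(methoxymethoxy)-3,4-dihydro-2H-chromene-8-carbaldehyde
Product: 23 (3R)-3-[2,4-dihydroxy-3-(3-methylbut-2-en-1-yl)phenyl]-7-hydroxy-5-methoxy-3,4-dihydro-2H-chromene-8-carbaldehyde (CNP0399843.1)
Conditions: HCl (about 1 M, catalytic amount relative to solvent), MeOH, rt; aq NaHCO3 work-up
Reagents that add atoms: none
Why: Acid-catalysed transacetalisation of the three MOM ethers to dimethoxymethane, under the dilute methanolic HCl conditions commonly used for MOM ethers of ortho-prenylphenols, which are mild enough that protonation of the prenyl double bond and closure to a dimethylchroman should stay slow, methanol also scavenging the formaldehyde unit, and C3 is not affected.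

**Compound list**
1 | 2,4-dihydroxy-6-methoxybenzaldehyde | COc1cc(O)cc(O)c1C=O | starting material
2 | 2-hydroxy-6-methoxy-4-(methoxymethoxy)benzaldehyde | COCOc1cc(O)c(C=O)c(OC)c1 | intermediate
3 | 3-bromo-2-hydroxy-6-methoxy-4-(methoxymethoxy)benzaldehyde | COCOc1cc(OC)c(C=O)c(O)c1Br | intermediate
4 | 2-bromo-6-(hydroxymethyl)-5-methoxy-3-(methoxymethoxy)phenol | COCOc1cc(OC)c(CO)c(O)c1Br | intermediate
5 | 2-bromo-5-methoxy-3-(methoxymethoxy)-6-[(4-methylphenyl)sulfonylmethyl]phenol | COc1cc(OCOC)c(Br)c(O)c1CS(=O)(=O)c1ccc(C)cc1 | intermediate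
6 | 4-bromoresorcinol | Oc1ccc(Br)c(O)c1 | starting material
7 | 1-bromo-2,4-bis(methoxymethoxy)benzene | COCOc1ccc(Br)c(OCOC)c1 | intermediate
8 | [2,4-bis(methoxymethoxy)phenyl]lithium | [Li]c1ccc(OCOC)cc1OCOC | intermediate
9 | 2-[2,4-bis(methoxymethoxy)phenyl]ethan-1-ol | OCCc1ccc(OCOC)cc1OCOC | intermediate
10 | prenyl bromide (1-bromo-3-methylbut-2-ene) | CC(C)=CCBr | starting material
11 | lithium 2-[3-lithio-2,4-bis(methoxymethoxy)phenyl]ethanolate | [Li]OCCc1ccc(OCOC)c([Li])c1OCOC | intermediate
12 | 2-[2,4-bis(methoxymethoxy)-3-(3-methylbut-2-en-1-yl)phenyl]ethan-1-ol | OCCc1ccc(OCOC)c(CC=C(C)C)c1OCOC | intermediate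
13 | 2-[2,4-bis(methoxymethoxy)-3-(3-methylbut-2-en-1-yl)phenyl]acetaldehyde | O=CCc1ccc(OCOC)c(CC=C(C)C)c1OCOC | intermediate
14 | 2-[2,4-bis(methoxymethoxy)-3-(3-methylbut-2-en-1-yl)phenyl]acetic acid | OC(=O)Cc1ccc(OCOC)c(CC=C(C)C)c1OCOC | intermediate
15 | 2-[2,4-bis(methoxymethoxy)-3-(3-methylbut-2-en-1-yl)phenyl]acetic 2,2-dimethylpropanoic anhydride | CC(C)(C)C(=O)OC(=O)Cc1ccc(OCOC)c(CC=C(C)C)c1OCOC | intermediate
16 | (Z)-ammonium enolate of 14 bound to N1 of (2S,3R)-HyperBTM | [O-]/C(=C\c1ccc(OCOC)c(CC=C(C)C)c1OCOC)[N+]1=C2Sc3ccccc3N2C[C@@H](C(C)C)[C@H]1c1ccccc1 | intermediate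
17 | 2-bromo-5-methoxy-3-(methoxymethoxy)-6-methylidenecyclohexa-2,4-dien-1-one | C=C1C(=O)C(Br)=C(OCOC)C=C1OC | intermediate
18 | (3R)-8-bromo-3-[2,4-bis(methoxymethoxy)-3-(3-methylbut-2-en-1-yl)phenyl]-5-methoxy-7-(methoxymethoxy)-3,4-dihydro-2H-chromen-2-one | COc1cc(OCOC)c(Br)c2c1C[C@H](c1ccc(OCOC)c(CC=C(C)C)c1OCOC)C(=O)O2 | intermediate
19 | 2-bromo-6-{(2R)-2-[2,4-bis(methoxymethoxy)-3-(3-methylbut-2-en-1-yl)phenyl]-3-hydroxypropyl}-5-methoxy-3-(methoxymethoxy)phenol | COc1cc(OCOC)c(Br)c(O)c1C[C@H](c1ccc(OCOC)c(CC=C(C)C)c1OCOC)CO | intermediate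
20 | (3R)-8-bromo-3-[2,4-bis(methoxymethoxy)-3-(3-methylbut-2-en-1-yl)phenyl]-5-methoxy-7-(methoxymethoxy)-3,4-dihydro-2H-chromene | COc1cc(OCOC)c(Br)c2c1C[C@H](c1ccc(OCOC)c(CC=C(C)C)c1OCOC)CO2 | intermediate
21 | 8-lithio derivative of 20 (Li in place of Br) | COc1cc(OCOC)c([Li])c2c1C[C@H](c1ccc(OCOC)c(CC=C(C)C)c1OCOC)CO2 | intermediate
22 | (3R)-3-[2,4-bis(methoxymethoxy)-3-(3-methylbut-2-en-1-yl)phenyl]-5-methoxy-7-(methoxymethoxy)-3,4-dihydro-2H-chromene-8-carbaldehyde | COc1cc(OCOC)c(C=O)c2c1C[C@H](c1ccc(OCOC)c(CC=C(C)C)c1OCOC)CO2 | intermediate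
23 | (3R)-3-[2,4-dihydroxy-3-(3-methylbut-2-en-1-yl)phenyl]-7-hydroxy-5-methoxy-3,4-dihydro-2H-chromene-8-carbaldehyde | COc1cc(O)c(C=O)c2c1C[C@H](c1ccc(O)c(CC=C(C)C)c1O)CO2 | target

**Totals and risks**
Total step count: 13 (ring A 4, ring B 4, union and endgame 5).
Longest linear sequence: 9 steps (1 to 23, or equally 6 to 23).

**Most likely to fail, first: step 9.**
- What may go wrong: self-condensation of the unsubstituted methide may outrun its capture by the low stationary concentration of catalytic enolate. Facial discrimination may be weak with the crowded ring B. The C3 configuration may erode by enolisation of the aryl lactone under carbonate.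
- The fallback replaces catalysis by auxiliary control and avoids the lactone. It sets out from 14 and 5 and comes back at 19.
- Acid 14 is taken through anhydride 15 and coupled with lithiated (R)-4-benzyl-1,3-oxazolidin-2-one to give (4R)-4-benzyl-3-{[2,4-bis(methoxymethoxy)-3-(3-methylbut-2-en-1-yl)phenyl]acetyl}-1,3-oxazolidin-2-one F1.
- Its chelated (Z)-sodium enolate (NaN(SiMe3)2, THF, −78 °C, used in excess) is combined with the sodium phenoxide of 5. The mixture is warmed to about −30 °C, so that methide 17 is released into a stoichiometric amount of nucleophile.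
- Attack anti to the benzyl group (Evans alkylation model) should give (4R)-4-benzyl-3-{(2R)-3-[3-bromo-2-hydroxy-6-methoxy-4-(methoxymethoxy)phenyl]-2-[2,4-bis(methoxymethoxy)-3-(3-methylbut-2-en-1-yl)phenyl]propanoyl}-1,3-oxazolidin-2-one F2.
- After a cold AcOH quench, LiBH4 (Et2O, one equivalent of H2O, 0 °C) removes the auxiliary reductively and gives 19.

**Second: step 2.**
- What may go wrong: site selectivity may be poor, with bromine entering C5 (para to the phenol) or both free positions.
- The fallback drops the halogen and installs the formyl group by phenol direction at the open-chain stage. It sets out from 2 and comes back at 22.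
- NaBH4 converts 2 into 2-(hydroxymethyl)-3-methoxy-5-(methoxymethoxy)phenol F3. TolSO2Na/AcOH then gives 3-methoxy-5-(methoxymethoxy)-2-[(4-methylphenyl)sulfonylmethyl]phenol F4.
- Under the conditions of step 9 with 14, this passes through 5-methoxy-3-(methoxymethoxy)-6-methylidenecyclohexa-2,4-dien-1-one F5 to (3R)-3-[2,4-bis(methoxymethoxy)-3-(3-methylbut-2-en-1-yl)phenyl]-5-methoxy-7-(methoxymethoxy)-3,4-dihydro-2H-chromen-2-one F6.
- LiAlH4 then gives 2-{(2R)-2-[2,4-bis(methoxymethoxy)-3-(3-methylbut-2-en-1-yl)phenyl]-3-hydroxypropyl}-3-methoxy-5-(methoxymethoxy)phenol F7.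
- In F7 the C8a phenol has a single free ortho carbon, C8. A Casnati–Skattebøl formylation (MgCl2, Et3N, paraformaldehyde, THF, reflux) reacts only ortho to a magnesium phenoxide, so it should give 3-{(2R)-2-[2,4-bis(methoxymethoxy)-3-(3-methylbut-2-en-1-yl)phenyl]-3-hydroxypropyl}-2-hydroxy-4-methoxy-6-(methoxymethoxy)benzaldehyde F8.
- Mitsunobu closure as in step 11 leads to 22. The price is an unblocked C8 during the annulation.

**Third: step 13.**
- What may go wrong: protonation of the prenyl double bond and its closure onto a flanking ring B phenol may compete with acetal cleavage.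
- The fallback replaces acidolysis by a protecting-group exchange that uses no Brønsted acid. It sets out from 22 and comes back at 23.
- TMSOTf and 2,2'-bipyridyl (MeCN, 0 °C) turn aryl MOM ethers, through bipyridinium acetal salts, into aryl silyl ethers. This gives (3R)-5-methoxy-3-[3-(3-methylbut-2-en-1-yl)-2,4-bis(trimethylsilyloxy)phenyl]-7-(trimethylsilyloxy)-3,4-dihydro-2H-chromene-8-carbaldehyde F9.
- F9 is hydrolysed at neutral pH (H2O, or KF in MeOH) to 23.

**Further compounds**
F1 | step 9 | (4R)-4-benzyl-3-{[2,4-bis(methoxymethoxy)-3-(3-methylbut-2-en-1-yl)phenyl]acetyl}-1,3-oxazolidin-2-one | O=C1OC[C@@H](Cc2ccccc2)N1C(=O)Cc1ccc(OCOC)c(CC=C(C)C)c1OCOC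
F2 | step 9 | (4R)-4-benzyl-3-{(2R)-3-[3-bromo-2-hydroxy-6-methoxy-4-(methoxymethoxy)phenyl]-2-[2,4-bis(methoxymethoxy)-3-(3-methylbut-2-en-1-yl)phenyl]propanoyl}-1,3-oxazolidin-2-one | COc1cc(OCOC)c(Br)c(O)c1C[C@H](c1ccc(OCOC)c(CC=C(C)C)c1OCOC)C(=O)N1[C@H](Cc2ccccc2)COC1=O
F3 | step 2 | 2-(hydroxymethyl)-3-methoxy-5-(methoxymethoxy)phenol | COCOc1cc(O)c(CO)c(OC)c1
F4 | step 2 | 3-methoxy-5-(methoxymethoxy)-2-[(4-methylphenyl)sulfonylmethyl]phenol | COc1cc(OCOC)cc(O)c1CS(=O)(=O)c1ccc(C)cc1
F5 | step 2 | 5-methoxy-3-(methoxymethoxy)-6-methylidenecyclohexa-2,4-dien-1-one | C=C1C(=O)C=C(OCOC)C=C1OC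
F6 | step 2 | (3R)-3-[2,4-bis(methoxymethoxy)-3-(3-methylbut-2-en-1-yl)phenyl]-5-methoxy-7-(methoxymethoxy)-3,4-dihydro-2H-chromen-2-one | COc1cc(OCOC)cc2c1C[C@H](c1ccc(OCOC)c(CC=C(C)C)c1OCOC)C(=O)O2
F7 | step 2 | 2-{(2R)-2-[2,4-bis(methoxymethoxy)-3-(3-methylbut-2-en-1-yl)phenyl]-3-hydroxypropyl}-3-methoxy-5-(methoxymethoxy)phenol | COc1cc(OCOC)cc(O)c1C[C@H](c1ccc(OCOC)c(CC=C(C)C)c1OCOC)CO
F8 | step 2 | 3-{(2R)-2-[2,4-bis(methoxymethoxy)-3-(3-methylbut-2-en-1-yl)phenyl]-3-hydroxypropyl}-2-hydroxy-4-methoxy-6-(methoxymethoxy)benzaldehyde | COc1cc(OCOC)c(C=O)c(O)c1C[C@H](c1ccc(OCOC)c(CC=C(C)C)c1OCOC)CO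
F9 | step 13 | (3R)-5-methoxy-3-[3-(3-methylbut-2-en-1-yl)-2,4-bis(trimethylsilyloxy)phenyl]-7-(trimethylsilyloxy)-3,4-dihydro-2H-chromene-8-carbaldehyde | COc1cc(O[Si](C)(C)C)c(C=O)c2c1C[C@H](c1ccc(O[Si](C)(C)C)c(CC=C(C)C)c1O[Si](C)(C)C)CO2
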